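## Structural features

The target 24 is a methylene-bridged pyrone–acylphloroglucinol: C3 of a 6-ethyl-4-hydroxy-5-methyl-2-pyrone is joined through one CH2 group to C1' of a benzene ring that carries no hydrogen. Around that ring, C2' bears OH, C3' a prenyl group, C4' OH, C5' an isobutyryl group and C6' a methoxy group, so only one of the three phloroglucinol oxygens is methylated. There is no stereocentre and no stereogenic double bond. The fragile parts are the prenyl alkene flanked by two phenols (acid closes it to a chroman, and it rules out hydrogenation and electrophilic halogen late in the route), the acidic pyrone OH with its ambident anion and diene character, and the lactone. The real difficulty is regiochemical: six different substituents must be placed around an arene whose parent, phloroglucinol, is symmetric, and the acyl group, the prenyl group and the single O-methyl must each find one specific carbon. The key step uses the fact that the C4' hydroxyl and the C5' isobutyryl group are neighbours and that C5' lies next to the C6' methoxy group. That is the pattern produced when a carboxylate adds to a 3-methoxy-type aryne spanning C4'–C5' and the acyl group then moves from oxygen to carbon.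

## Logic of the disconnections

24 to 23: the two O–CH2 bonds of the methoxymethyl acetals on O2' and on the pyrone O4 are cut. Both hydroxyls are acidic nucleophiles that would add to an aryne and compete in every alkylation, so they stay masked to the end. This does not simplify the skeleton, but every earlier intermediate then has at most one free OH. The forward cleavage must be mild enough not to cyclise the prenyl group onto a neighbouring phenol.

23 to 20 (through 22 and 21): the C3'–CH2 bond of the prenyl group is cut and traced back, through dienone 22, to the O4'–C(tertiary) bond of ether 21 and then to phenol 20. C3' is the only unsubstituted ring carbon and it is ortho to O4', so a [3,3] shift from oxygen delivers the carbon chain there with allyl inversion. The sensitive alkene is thereby absent from everything up to and including the aryne step. The forward steps require O-alkylation at the tertiary allyl terminus and a shift that ends at C3'; C5' is acylated and cannot re-aromatise.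

20 to 17 and 18: the C4'–O bond and the C5'–C(=O) bond are cut together. This is the strategic cut: the third ring oxygen and the acyl group arrive in one operation from a simple carboxylic acid, and the arene problem shrinks to a 1,2,4-trioxygenated ring bearing silicon and triflate on adjacent carbons. The forward step must add the carboxylate oxygen to C4' and not C5', must let the acyl shift outrun protonation, and must keep the aryne away from the pyrone diene.

17 to 14 (through 16 and 15): the S–O bond of the triflate is cut, the benzyl group is restored on O5', and the O–CH2 bond of the pyrone acetal is cut. The triflate is made last because it is the most sensitive group. O5' needs a protecting group that can be removed without touching the acetals on O2' and on the pyrone, hence the hydrogenolysable ether. The hydrogenolysis must spare the aryl–silicon bond and the pyrone.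

14 to 3 and 12: the bond between pyrone C3 and the bridging CH2 is cut. C3 of 3 is the nucleophilic carbon of a vinylogous acid, and in 12 the bridging carbon is an aldehyde, so a condensation–reduction joins two fragments of similar size. All organolithium chemistry is finished before the lactone enters. The forward step must condense at a doubly ortho-substituted aldehyde and reduce the alkylidene before a second pyrone adds to it.

12 to 8 (through 10): the C1'–CHO bond and the C4'–Si bond are cut. C1' lies between two coordinating oxygens, the cooperative site for deprotonation, and C4' carries bromine in 8 for exchange. Both substituents therefore enter at positions fixed by atoms already present, not by the electronic bias of an electrophilic substitution. The order matters: exchange and silylation come first, because the bromide would not survive the alkyllithium base, and the silyl group then shields the other ring hydrogen.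

8 to 4 (through 7 and 5): the acetal on O2' is cut, the C2'–O bond is traced back to a formyl carbon by oxygen insertion, and the benzyl ether is cut. Compound 4 already holds OMe, OH and Br on three consecutive carbons in the C6'/C5'/C4' order, and its formyl group sits para to the OH, exactly where O2' is needed. No halogenation or desymmetrisation of the arene is then required anywhere in the route. The forward oxygen insertion needs aryl migration, not hydride migration.

3 to 1 and 2: the C4–C5 bond and the O1–C2 bond of the pyrone are cut, leaving a symmetric ketone and a three-carbon bis-acylating agent. The ethyl and methyl groups of 3 are the two halves of 1, so no regiochemical question arises. The forward step needs C-acylation followed by O-acylation without a second acylation at C3.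

## Other disconnections considered

Alternative 1: The cut is the C3–C4 bond of the pyrone. In the forward direction a hindered lithium amide would deprotonate the acyl CH2 of the Z enol ester A2. The ester enolate would attack the methyl ester held cis to it across the enol double bond, a six-membered Claisen condensation with loss of methoxide. The product A1 is the bis(methoxymethyl) ether of 24 with the pyrone OH already free.
- In its favour: the pyrone is made last, so its acidic OH, diene and lactone never meet an aryne or an organolithium. The CH2 bridge comes from a plain 3-arylpropanoic acid and not from a condensation at a crowded aldehyde. Only one acetal cleavage separates A1 from 24, which is better than the three steps that follow the key step of the chosen plan.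
- Against it here: A2 already contains the complete hexasubstituted arene, so the placement of the O-methyl, acyl and prenyl groups is postponed and still needs its own solution. The aryl isopropyl ketone of A2 has an α-hydrogen at least as acidic as the ester CH2, so ketone enolate chemistry could compete. An ester enolate whose leaving group is itself an enolate can fragment to a ketene. Only the Z enol ester can close, and O-acylation of a β-keto ester does not set that geometry reliably.
- Comparison: on structure, the chosen plan solves the arene substitution pattern in its key step, while this one solves the pyrone, the easier ring. On mechanism, the Claisen closure is classical and is equal or better in precedent than an aryne insertion on so substituted a substrate, but it has more competing enolisation paths. On step economy, the end game is shorter, yet the unsolved arene, the two-carbon side chain and the stereodefined enol ester should make the total at least as long.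

Alternative 2: The cut removes three arene bonds, C2'–C3', C4'–C5' and C1'–C2', so the benzene ring is assembled from cyclobutenone A4 and siloxyalkyne A5. On heating, A4 should open in a four-electron electrocyclic step to a vinylketene. This adds [2+2] to the electron-rich alkyne, the ketene carbonyl carbon bonding to the prenyl-bearing alkyne carbon. Four-electron opening of the new cyclobutenone, six-electron closure of the dienylketene and tautomerisation would give phenol A3.
- In its favour: A3 emerges with the three oxygens already distinguished (free OH at C2', silyl ether at C4', methyl ether at C6'). The prenyl group is placed at C3' by the pericyclic sequence, so no late C-prenylation is needed, and on this point it is better than the chosen plan. It is convergent and needs no reagent.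
- Against it here: A3 still lacks the isobutyryl group. Acylating C5', a carbon flanked by two oxygens, would call for Friedel–Crafts or Fries conditions in the presence of an acid-sensitive prenyl group and the pyrone. A4 carries the whole pyrone on the ring sp3 carbon and has no short, secure preparation. The thermal cascade exposes ketene intermediates to the pyrone diene and to the prenyl alkene. A5 is moisture-sensitive and needs several steps itself.
- Comparison: on structure, the alternative builds the ring and the prenyl position at once but leaves the acyl group open, while the chosen plan installs acyl and oxygen together and leaves the prenyl group for later; each defers one substituent. On mechanism, both rely on a reactive intermediate (vinylketene or aryne) whose regiochemistry is set by an alkoxy group, and they are equal in that respect. On step economy, the counts should be close, the alternative spending its steps on A4, A5 and the late acylation.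

Alternative 3: The cut is the C5'–C6' bond, so the arene arises from one ring of the methylene-bridged bis-pyranone A7. A magnesium alkoxide in its parent alcohol would open the 2-methoxy-4-pyranone that bears the 3-methyl-2-oxobutyl chain by adding at its acetal carbon. The chelated 1,3-diketone carbanion then attacks the resulting ketene acetal carbon, methoxide leaves, and enolisation gives the acylresorcinol A6.
- In its favour: the acyl group, both phenols and the single O-methyl come out in the right places by construction, without protecting groups and without any aromatic substitution. The free resorcinol of A6 should accept a prenyl group at C3' more readily than the mono-phenol 20, which is a point in its favour over the chosen plan.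
- Against it here: A7 holds two nearly identical 2-methoxy-4-pyranones, and the alkoxide cannot be directed to open only one. The opened polyketone can close in other ways, back to a pyranone or by aldol condensation to a different arene. Making A7 requires an unsymmetrical methylene bridge between two different pyranones and O-methylation of ambident pyrone anions at the less favoured oxygen. At the end the surviving 2-methoxy-4-pyranone must be converted to the 4-hydroxy-2-pyrone of 24 without loss of the aryl methyl ether.
- Comparison: on structure, this route maps most directly onto the target and is free of protecting groups, which is better on paper. On mechanism, it replaces one well-defined regiochemical event (addition to an unsymmetrical aryne) with a cascade that has several cyclisation modes of similar energy, which is worse for predictability. On step economy, it could be shorter, but only if every ambident alkylation and the bridge formation were selective, which cannot be assumed.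

Key step: step 11

Remarks on the chemistry:
- Locants: pyrone atoms are O1 and C2–C6; arene carbons are primed as in the target, with C1' bearing the CH2 bridge.
- The key-step precursor 17 and product 20 map atom for atom onto the target (C1' CH2, C2' O, C3' H, C4' Si then O, C5' triflate then acyl, C6' OMe); no structural correction was needed.
- Design of the arene: a sequence that oxygenates and brominates a 2,6-dioxygenated benzyl ring step by step was weighed and not adopted. In such a ring C3' and C5' are both ortho/para to two oxygens, and electrophiles cannot be relied on to tell them apart. In the route below every arene substituent is placed either by the starting material 4 or by a lithiation whose position is fixed by atoms already present.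
- Assumption: tert-butyl 2-methylbut-3-en-2-yl carbonate (step 12) is treated as a purchasable reagent.

## Route

Step 1
Reactants: 1 3-pentanone; 2 malonyl dichloride
Product: 3 6-ethyl-4-hydroxy-5-methyl-2H-pyran-2-one
Conditions: 2 (1 equiv), 1 (3 equiv, neat), 0 °C → rt, 48 h; H2O, filter
Reagents that add atoms: none
Why: Pyrone annulation of a ketone with malonyl dichloride: C-acylation of the enol of 1 at the α-carbon, then O-acylation of the enolised 1,3-diketone by the second acid chloride, closes the lactone. Because 1 is symmetric, the α-carbon with its methyl becomes C5 and the carbonyl carbon with its ethyl becomes C6 without ambiguity; the excess of 1 limits a second acylation of 3 at C3.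

Step 2
Reactants: 4 5-bromovanillin (3-bromo-4-hydroxy-5-methoxybenzaldehyde)
Product: 5 4-(benzyloxy)-3-bromo-5-methoxybenzaldehyde
Conditions: BnBr, K2CO3, DMF, 50 °C
Reagents that add atoms: benzyl bromide, BrCc1ccccc1
Why: Williamson etherification of the phenoxide; the benzyl group masks O5' until the triflate is needed and should withstand peracid, mild base and butyllithium at low temperature.

Step 3
Reactants: 5 4-(benzyloxy)-3-bromo-5-methoxybenzaldehyde
Product: 7 4-(benzyloxy)-3-bromo-5-methoxyphenol, via aryl formate 6 (not isolated)
Conditions: mCPBA, CH2Cl2, rt; aq. NaHCO3 wash; then K2CO3 (0.2 equiv), MeOH, rt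
Reagents that add atoms: 3-chloroperoxybenzoic acid, O=C(OO)c1cccc(Cl)c1
Why: Baeyer–Villiger oxidation of an electron-rich benzaldehyde (Dakin-type): the para-alkoxyaryl group migrates in preference to hydride, and mild methanolysis of formate 6 frees the phenol that becomes O2'.

Step 4
Reactants: 7 4-(benzyloxy)-3-bromo-5-methoxyphenol
Product: 8 2-(benzyloxy)-1-bromo-3-methoxy-5-(methoxymethoxy)benzene
Conditions: MOMCl, i-Pr2NEt, CH2Cl2, 0 °C → rt
Reagents that add atoms: chloromethyl methyl ether, COCCl
Why: Acetal ether formation under amine base; the methoxymethyl group protects O2' to the end of the route and is the stronger of the two directing groups used in step 6.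

Step 5
Reactants: 8 2-(benzyloxy)-1-bromo-3-methoxy-5-(methoxymethoxy)benzene
Product: 10 [2-(benzyloxy)-3-methoxy-5-(methoxymethoxy)phenyl]trimethylsilane, via aryllithium 9 (not isolated)
Conditions: n-BuLi (1.05 equiv), THF, −78 °C, 15 min; TMSCl (1.2 equiv), −78 °C → rt
Reagents that add atoms: chlorotrimethylsilane, C[Si](C)(C)Cl
Why: Bromine–lithium exchange is much faster than any deprotonation at −78 °C, so silicon enters exactly at the former C–Br carbon (C4'); quenching aryllithium 9 cold forestalls proton transfer from the benzylic CH2.

Step 6
Reactants: 10 [2-(benzyloxy)-3-methoxy-5-(methoxymethoxy)phenyl]trimethylsilane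
Product: 12 3-(benzyloxy)-2-methoxy-6-(methoxymethoxy)-4-(trimethylsilyl)benzaldehyde, via aryllithium 11 (not isolated)
Conditions: n-BuLi (1.3 equiv), TMEDA (1.3 equiv), THF, −78 → 0 °C, 1 h; DMF (3 equiv), −78 °C → rt; H2O
Reagents that add atoms: N,N-dimethylformamide, CN(C)C=O
Why: Directed ortho-metalation: of the two ring hydrogens only the one between the methoxy and methoxymethoxy groups is flanked by two coordinating oxygens, and the other is shielded by the trimethylsilyl group, so lithiation and formylation should occur at C1' only.

Step 7
Reactants: 3 6-ethyl-4-hydroxy-5-methyl-2H-pyran-2-one; 12 3-(benzyloxy)-2-methoxy-6-(methoxymethoxy)-4-(trimethylsilyl)benzaldehyde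
Product: 14 3-{[3-(benzyloxy)-2-methoxy-6-(methoxymethoxy)-4-(trimethylsilyl)phenyl]methyl}-6-ethyl-4-hydroxy-5-methyl-2H-pyran-2-one, via Knoevenagel alkylidene 13 (not isolated)
Conditions: L-proline (20 mol %), Hantzsch ester (1.2 equiv), CH2Cl2, rt → 40 °C
Reagents that add atoms: none
Why: Three-component reductive alkylation: proline-catalysed Knoevenagel condensation at the nucleophilic C3 of 3 gives alkylidene 13, which the Hantzsch ester should reduce by conjugate hydride transfer before a second pyrone can add. The medium is neutral to weakly acidic, which the aryl–silicon bond and the acetal tolerate.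

Step 8
Reactants: 14 3-{[3-(benzyloxy)-2-methoxy-6-(methoxymethoxy)-4-(trimethylsilyl)phenyl]methyl}-6-ethyl-4-hydroxy-5-methyl-2H-pyran-2-one
Product: 15 3-{[3-(benzyloxy)-2-methoxy-6-(methoxymethoxy)-4-(trimethylsilyl)phenyl]methyl}-6-ethyl-4-(methoxymethoxy)-5-methyl-2H-pyran-2-one
Conditions: MOMCl, i-Pr2NEt, CH2Cl2, 0 °C
Reagents that add atoms: chloromethyl methyl ether, COCCl
Why: O-Alkylation of the vinylogous acid with a hard electrophile; C3 is blocked and alkylation at O4 keeps the conjugated 2-pyrone, so the 4-(methoxymethoxy) isomer should predominate.

Step 9
Reactants: 15 3-{[3-(benzyloxy)-2-methoxy-6-(methoxymethoxy)-4-(trimethylsilyl)phenyl]methyl}-6-ethyl-4-(methoxymethoxy)-5-methyl-2H-pyran-2-one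
Product: 16 6-ethyl-3-{[3-hydroxy-2-methoxy-6-(methoxymethoxy)-4-(trimethylsilyl)phenyl]methyl}-4-(methoxymethoxy)-5-methyl-2H-pyran-2-one
Conditions: H2 (1 atm), Pd/C (10 wt % palladium on carbon), EtOAc, rt
Reagents that add atoms: none
Why: Hydrogenolysis of the benzyl aryl ether over palladium; the aryl–silicon bond, both acetals and the fully substituted pyrone are expected to be inert at 1 atm and short reaction time.

Step 10
Reactants: 16 6-ethyl-3-{[3-hydroxy-2-methoxy-6-(methoxymethoxy)-4-(trimethylsilyl)phenyl]methyl}-4-(methoxymethoxy)-5-methyl-2H-pyran-2-one
Product: 17 3-{[6-ethyl-4-(methoxymethoxy)-5-methyl-2-oxo-2H-pyran-3-yl]methyl}-2-methoxy-4-(methoxymethoxy)-6-(trimethylsilyl)phenyl trifluoromethanesulfonate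
Conditions: Tf2O (1.2 equiv), pyridine, CH2Cl2, −40 → 0 °C
Reagents that add atoms: trifluoromethanesulfonic anhydride, O=S(=O)(OS(=O)(=O)C(F)(F)F)C(F)(F)F
Why: Sulfonylation of the phenol flanked by methoxy and trimethylsilyl groups, the usual last step in making ortho-silylaryl triflates; low temperature and the pyridine buffer protect the acetals.

Step 11
Reactants: 17 3-{[6-ethyl-4-(methoxymethoxy)-5-methyl-2-oxo-2H-pyran-3-yl]methyl}-2-methoxy-4-(methoxymethoxy)-6-(trimethylsilyl)phenyl trifluoromethanesulfonate; 18 isobutyric acid
Product: 20 6-ethyl-3-{[4-hydroxy-2-methoxy-6-(methoxymethoxy)-3-(2-methylpropanoyl)phenyl]methyl}-4-(methoxymethoxy)-5-methyl-2H-pyran-2-one, via aryne 19 (not isolated)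
Conditions: 18 (2 equiv), CsF (5 equiv), THF, rt, 30 min; then 17 added over 2 h, 80 °C (sealed tube); aq. NH4Cl
Reagents that add atoms: none
Why: Fluoride attacks the silicon on C4' and triflate leaves from C5', giving aryne 19. The acid has been turned into cesium isobutyrate by the excess CsF beforehand, and a carboxylate oxygen adds to C4'. That carbon is preferred because the C6' methoxy group, by inductive withdrawal and the bond-angle distortion it causes, makes C5' the better site for the developing aryl anion. The C5' anion then attacks the ester carbonyl two atoms away, and the four-membered alkoxide opens by C–O cleavage to the phenoxide of the ortho-hydroxyaryl ketone, a net 1,3 shift of the acyl group from oxygen to carbon that forms C4'–O and C5'–C(=O). The closest known reaction type is the fluoride-induced insertion of arynes into the C–O bond of carboxylic acids, used here on a more heavily substituted aryne. No ring is closed and no stereocentre is formed. The step needs three selectivities: the site of addition, secured by the methoxy group; acyl shift ahead of protonation of the aryl anion, helped by pre-neutralising the acid, aprotic THF and slow addition of 17; and capture by carboxylate ahead of Diels–Alder addition of the aryne to the pyrone of a second molecule, helped by the excess of carboxylate, dilution and the fully substituted pyrone. Both acidic hydroxyls are masked as acetals, which CsF in THF should leave intact.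

Step 12
Reactants: 20 6-ethyl-3-{[4-hydroxy-2-methoxy-6-(methoxymethoxy)-3-(2-methylpropanoyl)phenyl]methyl}-4-(methoxymethoxy)-5-methyl-2H-pyran-2-one
Product: 21 6-ethyl-3-{[2-methoxy-6-(methoxymethoxy)-4-[(2-methylbut-3-en-2-yl)oxy]-3-(2-methylpropanoyl)phenyl]methyl}-4-(methoxymethoxy)-5-methyl-2H-pyran-2-one
Conditions: tert-butyl 2-methylbut-3-en-2-yl carbonate (1.5 equiv), Pd(PPh3)4 (5 mol %), THF, 0 °C
Reagents that add atoms: tert-butyl 2-methylbut-3-en-2-yl carbonate, C=CC(C)(C)OC(=O)OC(C)(C)C
Why: Tsuji–Trost-type decarboxylative etherification: zerovalent palladium ionises the carbonate to a 1,1-dimethylallyl complex and tert-butoxide, which deprotonates the phenol. The phenoxide should attack the more substituted allyl terminus under kinetic control at low temperature to give the tertiary ether.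

Step 13
Reactants: 21 6-ethyl-3-{[2-methoxy-6-(methoxymethoxy)-4-[(2-methylbut-3-en-2-yl)oxy]-3-(2-methylpropanoyl)phenyl]methyl}-4-(methoxymethoxy)-5-methyl-2H-pyran-2-one
Product: 23 6-ethyl-3-{[4-hydroxy-2-methoxy-6-(methoxymethoxy)-5-(3-methylbut-2-en-1-yl)-3-(2-methylpropanoyl)phenyl]methyl}-4-(methoxymethoxy)-5-methyl-2H-pyran-2-one, via cyclohexadienone 22 (not isolated)
Conditions: toluene, 110 °C
Reagents that add atoms: none
Why: Aromatic Claisen rearrangement: the [3,3] shift moves the allyl unit with inversion to C3', the only ortho carbon that can re-aromatise because C5' is acylated. Dienone 22 tautomerises to the phenol, which is again hydrogen-bonded to the ketone.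

Step 14
Reactants: 23 6-ethyl-3-{[4-hydroxy-2-methoxy-6-(methoxymethoxy)-5-(3-methylbut-2-en-1-yl)-3-(2-methylpropanoyl)phenyl]methyl}-4-(methoxymethoxy)-5-methyl-2H-pyran-2-one
Product: 24 3-{[2,4-dihydroxy-6-methoxy-3-(3-methylbut-2-en-1-yl)-5-(2-methylpropanoyl)phenyl]methyl}-6-ethyl-4-hydroxy-5-methyl-2H-pyran-2-one (CNP0149198.0)
Conditions: HCl (3 M aq.), MeOH, rt → 40 °C
Reagents that add atoms: none
Why: Acid-catalysed acetal exchange with methanol removes both methoxymethyl groups, the vinylogous-ester acetal on the pyrone first and the aryl acetal more slowly. Dilute acid at or near room temperature is chosen because ortho-prenyl phenols need stronger acid or heat to cyclise to chromans.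

## Compound list

1 | 3-pentanone | CCC(=O)CC | starting material
2 | malonyl dichloride | O=C(Cl)CC(=O)Cl | starting material
3 | 6-ethyl-4-hydroxy-5-methyl-2H-pyran-2-one | CCc1oc(=O)cc(O)c1C | intermediate
4 | 5-bromovanillin (3-bromo-4-hydroxy-5-methoxybenzaldehyde) | COc1cc(C=O)cc(Br)c1O | starting material
5 | 4-(benzyloxy)-3-bromo-5-methoxybenzaldehyde | COc1cc(C=O)cc(Br)c1OCc1ccccc1 | intermediate
6 | 4-(benzyloxy)-3-bromo-5-methoxyphenyl formate (not isolated) | COc1cc(OC=O)cc(Br)c1OCc1ccccc1 | intermediate
7 | 4-(benzyloxy)-3-bromo-5-methoxyphenol | COc1cc(O)cc(Br)c1OCc1ccccc1 | intermediate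
8 | 2-(benzyloxy)-1-bromo-3-methoxy-5-(methoxymethoxy)benzene | COCOc1cc(OC)c(OCc2ccccc2)c(Br)c1 | intermediate
9 | [2-(benzyloxy)-3-methoxy-5-(methoxymethoxy)phenyl]lithium (not isolated) | [Li]c1cc(OCOC)cc(OC)c1OCc1ccccc1 | intermediate
10 | [2-(benzyloxy)-3-methoxy-5-(methoxymethoxy)phenyl]trimethylsilane | COCOc1cc(OC)c(OCc2ccccc2)c([Si](C)(C)C)c1 | intermediate
11 | [3-(benzyloxy)-2-methoxy-6-(methoxymethoxy)-4-(trimethylsilyl)phenyl]lithium (not isolated) | [Li]c1c(OC)c(OCc2ccccc2)c([Si](C)(C)C)cc1OCOC | intermediate
12 | 3-(benzyloxy)-2-methoxy-6-(methoxymethoxy)-4-(trimethylsilyl)benzaldehyde | O=Cc1c(OC)c(OCc2ccccc2)c([Si](C)(C)C)cc1OCOC | intermediate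
13 | 3-{[3-(benzyloxy)-2-methoxy-6-(methoxymethoxy)-4-(trimethylsilyl)phenyl]methylidene}-6-ethyl-5-methyl-2H-pyran-2,4(3H)-dione (not isolated; alkene geometry undefined, both isomers reduce to 14) | CCC1=C(C)C(=O)C(=Cc2c(OC)c(OCc3ccccc3)c([Si](C)(C)C)cc2OCOC)C(=O)O1 | intermediate
14 | 3-{[3-(benzyloxy)-2-methoxy-6-(methoxymethoxy)-4-(trimethylsilyl)phenyl]methyl}-6-ethyl-4-hydroxy-5-methyl-2H-pyran-2-one | CCc1oc(=O)c(Cc2c(OC)c(OCc3ccccc3)c([Si](C)(C)C)cc2OCOC)c(O)c1C | intermediate
15 | 3-{[3-(benzyloxy)-2-methoxy-6-(methoxymethoxy)-4-(trimethylsilyl)phenyl]methyl}-6-ethyl-4-(methoxymethoxy)-5-methyl-2H-pyran-2-one | CCc1oc(=O)c(Cc2c(OC)c(OCc3ccccc3)c([Si](C)(C)C)cc2OCOC)c(OCOC)c1C | intermediate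
16 | 6-ethyl-3-{[3-hydroxy-2-methoxy-6-(methoxymethoxy)-4-(trimethylsilyl)phenyl]methyl}-4-(methoxymethoxy)-5-methyl-2H-pyran-2-one | CCc1oc(=O)c(Cc2c(OC)c(O)c([Si](C)(C)C)cc2OCOC)c(OCOC)c1C | intermediate
17 | 3-{[6-ethyl-4-(methoxymethoxy)-5-methyl-2-oxo-2H-pyran-3-yl]methyl}-2-methoxy-4-(methoxymethoxy)-6-(trimethylsilyl)phenyl trifluoromethanesulfonate | COc1c(OS(=O)(=O)C(F)(F)F)c([Si](C)(C)C)cc(OCOC)c1Cc1c(OCOC)c(C)c(CC)oc1=O | intermediate
18 | isobutyric acid (2-methylpropanoic acid) | CC(C)C(=O)O | starting material
19 | 6-ethyl-3-{[2-methoxy-6-(methoxymethoxy)-3,4-didehydrophenyl]methyl}-4-(methoxymethoxy)-5-methyl-2H-pyran-2-one, the C4'–C5' aryne (not isolated) | COC1=C(Cc2c(OCOC)c(C)c(CC)oc2=O)C(OCOC)=CC#C1 | intermediate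
20 | 6-ethyl-3-{[4-hydroxy-2-methoxy-6-(methoxymethoxy)-3-(2-methylpropanoyl)phenyl]methyl}-4-(methoxymethoxy)-5-methyl-2H-pyran-2-one | COc1c(C(=O)C(C)C)c(O)cc(OCOC)c1Cc1c(OCOC)c(C)c(CC)oc1=O | intermediate
21 | 6-ethyl-3-{[2-methoxy-6-(methoxymethoxy)-4-[(2-methylbut-3-en-2-yl)oxy]-3-(2-methylpropanoyl)phenyl]methyl}-4-(methoxymethoxy)-5-methyl-2H-pyran-2-one | COc1c(C(=O)C(C)C)c(OC(C)(C)C=C)cc(OCOC)c1Cc1c(OCOC)c(C)c(CC)oc1=O | intermediate
22 | 6-ethyl-3-{[6-methoxy-2-(methoxymethoxy)-3-(3-methylbut-2-en-1-yl)-5-(2-methylpropanoyl)-4-oxocyclohexa-1,5-dien-1-yl]methyl}-4-(methoxymethoxy)-5-methyl-2H-pyran-2-one (not isolated; racemic at the ring CH) | COC1=C(C(=O)C(C)C)C(=O)C(CC=C(C)C)C(OCOC)=C1Cc1c(OCOC)c(C)c(CC)oc1=O | intermediate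
23 | 6-ethyl-3-{[4-hydroxy-2-methoxy-6-(methoxymethoxy)-5-(3-methylbut-2-en-1-yl)-3-(2-methylpropanoyl)phenyl]methyl}-4-(methoxymethoxy)-5-methyl-2H-pyran-2-one | COc1c(C(=O)C(C)C)c(O)c(CC=C(C)C)c(OCOC)c1Cc1c(OCOC)c(C)c(CC)oc1=O | intermediate
24 | 3-{[2,4-dihydroxy-6-methoxy-3-(3-methylbut-2-en-1-yl)-5-(2-methylpropanoyl)phenyl]methyl}-6-ethyl-4-hydroxy-5-methyl-2H-pyran-2-one (CNP0149198.0; no stereocentre) | CCc1oc(=O)c(Cc2c(O)c(CC=C(C)C)c(O)c(C(=O)C(C)C)c2OC)c(O)c1C | target

## Step count and least certain steps

Total step count: 14. Longest linear sequence: 13 steps (steps 2 to 14, from 4 to 24); step 1 supplies 3 to step 7.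

Step 11 (key step). The most likely failure is protonation of the C5' aryl anion before the acyl group has shifted, which would leave a simple aryl ester with hydrogen at C5'. Next in likelihood are cycloaddition of the aryne to the pyrone of another molecule and arylation of the product phenoxide by a second aryne. All three arise because the aryne is long-lived relative to a crowded intramolecular acyl transfer next to a methoxy group. Fallback, setting out from 17 and returning at 20: aryne 19 would be generated with CsF in DMF as solvent and reagent. It should insert into the formamide C=O bond in a formal [2+2] sense with the same polarity (oxygen to C4', carbon to C5'), and aqueous hydrolysis of the aminal should give the salicylaldehyde 6-ethyl-3-{[3-formyl-4-hydroxy-2-methoxy-6-(methoxymethoxy)phenyl]methyl}-4-(methoxymethoxy)-5-methyl-2H-pyran-2-one F1. Addition of i-PrMgCl in the presence of CeCl3 (THF, −78 °C; the first equivalent deprotonates the phenol) should give the racemic carbinol 6-ethyl-3-{[4-hydroxy-3-(1-hydroxy-2-methylpropyl)-2-methoxy-6-(methoxymethoxy)phenyl]methyl}-4-(methoxymethoxy)-5-methyl-2H-pyran-2-one F2. MnO2 in CH2Cl2 would then oxidise the benzylic alcohol to the ketone 20.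

Step 7. The aldehyde of 12 is flanked by two ortho oxygens and buttressed by a third substituent, so iminium formation and condensation may be slow. If hydride transfer lags, a second pyrone can add to the alkylidene and give a bis-pyrone adduct. Fallback, setting out from 12 and returning at 14: NaBH4 (MeOH, 0 °C) would reduce 12 to [3-(benzyloxy)-2-methoxy-6-(methoxymethoxy)-4-(trimethylsilyl)phenyl]methanol F3. With catalytic Bi(OTf)3 in MeNO2 at rt this doubly ortho-oxygenated benzylic alcohol should ionise, and the cation should be captured at C3 of 3 (dehydrative Friedel–Crafts-type C-benzylation of a 4-hydroxypyrone) to give 14.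

Step 12. The phenol of 20 is hydrogen-bonded to the ketone and its phenoxide is a weak nucleophile, so etherification may stall. Prolonged contact with the palladium catalyst can also isomerise the tertiary ether to the linear prenyl ether, which on rearrangement would deliver the wrong, 1,1-dimethylallyl, substituent. Fallback, setting out from 20 and returning at 23 (it replaces steps 12 and 13): the sodium phenoxide of 20 (NaH, toluene) would be treated with prenyl bromide at rt. In a non-polar solvent the tight ion pair directs alkylation to the ortho carbon, and C3' is the only one free. No new compound arises (F0).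

Step 14. The freed C2' phenol or the C4' phenol may add across the prenyl double bond under acid to give a 2,2-dimethylchroman, or the hindered C2' acetal may cleave incompletely under conditions mild enough to avoid that. Fallback, setting out from 20 and ending at 24 (it replaces steps 12 to 14): both acetals of 20 would be cleaved first (HCl, MeOH, 40 °C; no alkene is present) to give 3-{[4,6-dihydroxy-2-methoxy-3-(2-methylpropanoyl)phenyl]methyl}-6-ethyl-4-hydroxy-5-methyl-2H-pyran-2-one F4. The free acylresorcinol would then be C-prenylated at C3', its only open ring carbon, with prenyl bromide and aqueous KOH at 0 °C, the classical alkylation of acylresorcinol anions, to give 24 without any acid after the alkene is in place.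

Step 1. Under the HCl that is released, the product pyrone can be acylated again at C3 by 2, and the ketone can self-condense, so the direct annulation may be low-yielding and messy. Fallback, setting out from 1 and returning at 3: 1 would be converted to trimethyl(pent-2-en-3-yloxy)silane F5 (TMSCl, Et3N, NaI, MeCN; the geometry is immaterial). The isolated enol silyl ether would then be combined with 2 in Et2O at −78 °C → rt, where C-acylation and ring closure proceed without free ketone or accumulating acid.

## Further compounds

F1 | step 11 | 6-ethyl-3-{[3-formyl-4-hydroxy-2-methoxy-6-(methoxymethoxy)phenyl]methyl}-4-(methoxymethoxy)-5-methyl-2H-pyran-2-one | COc1c(C=O)c(O)cc(OCOC)c1Cc1c(OCOC)c(C)c(CC)oc1=O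
F2 | step 11 | 6-ethyl-3-{[4-hydroxy-3-(1-hydroxy-2-methylpropyl)-2-methoxy-6-(methoxymethoxy)phenyl]methyl}-4-(methoxymethoxy)-5-methyl-2H-pyran-2-one (racemic) | COc1c(C(O)C(C)C)c(O)cc(OCOC)c1Cc1c(OCOC)c(C)c(CC)oc1=O
F3 | step 7 | [3-(benzyloxy)-2-methoxy-6-(methoxymethoxy)-4-(trimethylsilyl)phenyl]methanol | OCc1c(OC)c(OCc2ccccc2)c([Si](C)(C)C)cc1OCOC
F0 | step 12 | none | none
F4 | step 14 | 3-{[4,6-dihydroxy-2-methoxy-3-(2-methylpropanoyl)phenyl]methyl}-6-ethyl-4-hydroxy-5-methyl-2H-pyran-2-one | CCc1oc(=O)c(Cc2c(O)cc(O)c(C(=O)C(C)C)c2OC)c(O)c1C
F5 | step 1 | trimethyl(pent-2-en-3-yloxy)silane (E/Z mixture) | CC=C(CC)O[Si](C)(C)C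
A1 | alternative 1 | 6-ethyl-4-hydroxy-3-{[2-methoxy-4,6-bis(methoxymethoxy)-5-(3-methylbut-2-en-1-yl)-3-(2-methylpropanoyl)phenyl]methyl}-5-methyl-2H-pyran-2-one | CCc1oc(=O)c(Cc2c(OCOC)c(CC=C(C)C)c(OCOC)c(C(=O)C(C)C)c2OC)c(O)c1C
A2 | alternative 1 | methyl (Z)-3-({3-[2-methoxy-4,6-bis(methoxymethoxy)-5-(3-methylbut-2-en-1-yl)-3-(2-methylpropanoyl)phenyl]propanoyl}oxy)-2-methylpent-2-enoate | CC/C(OC(=O)CCc1c(OCOC)c(CC=C(C)C)c(OCOC)c(C(=O)C(C)C)c1OC)=C(\C)C(=O)OC
A3 | alternative 2 | 6-ethyl-3-{[2-hydroxy-6-methoxy-3-(3-methylbut-2-en-1-yl)-4-(triisopropylsilyloxy)phenyl]methyl}-4-(methoxymethoxy)-5-methyl-2H-pyran-2-one | Oc1c(CC=C(C)C)c(O[Si](C(C)C)(C(C)C)C(C)C)cc(OC)c1Cc1c(OCOC)c(C)c(CC)oc1=O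
A4 | alternative 2 | 4-{[6-ethyl-4-(methoxymethoxy)-5-methyl-2-oxo-2H-pyran-3-yl]methyl}-3-methoxycyclobut-2-en-1-one (racemic) | COC1=CC(=O)C1Cc1c(OCOC)c(C)c(CC)oc1=O
A5 | alternative 2 | triisopropyl[(5-methylhex-4-en-1-yn-1-yl)oxy]silane | CC(C)=CCC#CO[Si](C(C)C)(C(C)C)C(C)C
A6 | alternative 3 | 1-{3-[(6-ethyl-2-methoxy-5-methyl-4-oxo-4H-pyran-3-yl)methyl]-4,6-dihydroxy-2-methoxyphenyl}-2-methylpropan-1-one | COc1c(Cc2c(OC)oc(CC)c(C)c2=O)c(O)cc(O)c1C(=O)C(C)C
A7 | alternative 3 | 6-ethyl-2-methoxy-3-{[2-methoxy-6-(3-methyl-2-oxobutyl)-4-oxo-4H-pyran-3-yl]methyl}-5-methyl-4H-pyran-4-one | COc1oc(CC(=O)C(C)C)cc(=O)c1Cc1c(OC)oc(CC)c(C)c1=O
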